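**Retrosynthetic overview**

1. The strategy rests on C2: it is an allylic carbinol carbon between the quaternary C1 of ring A (C1 carries the C15 methyl and no hydrogen) and the Z‑C3=C4 alkene of the ten‑membered ring (C1–C10). Cutting C2–C3 gives a non‑enolisable C2 aldehyde and a Z‑alkenyl iodide at C3 (36), rejoined by a Nozaki–Hiyama–Kishi coupling; Cl‑6 is put in last by inversion of a C6 oxygen.
2. 36 ⇒ C6–C7 bond by reagent‑controlled γ‑alkoxyallylboration of a C7 lactol with an enyne allyl ether (C3–C6, C16), then oxidative closure of the C7–O–C19 γ‑lactone.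
3. C8–C9 bond ⇒ aldol of an α‑silyloxy‑β‑methylbutanolide enolate (C7, C8, C17–C19) with the ring A C9 aldehyde, then oxidation and Felkin–Anh reduction to set C9.
4. Ring A (C1, C10–C14) ⇒ iminium‑catalysed Diels–Alder reaction of an E formyl methacrylate with (E)‑piperylene, then two hydroxyl‑directed epoxidations linked by an epoxide‑to‑allylic‑alcohol isomerisation.
5. Ring order: ring A (step 2); butanolide brought in with 12 and re‑formed as the C19 lactone (step 20); 13,14‑epoxide (step 22); ten‑membered ring (step 28).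

Key step: step 28

Remark: carbons are numbered as in the target (ring A = C1, C10–C14; C2 and the C15 methyl on C1, C9 on C10, the C20 methyl on C11); α is the face of ring A that carries C2, β the face that carries C15; the C6 oxygen is carried as a p‑methoxybenzyl ether, and (R)‑4‑methyldihydrofuran‑2(3H)‑one is assumed to be purchasable.

**Route**

Step 1
Reactants: 1 ethyl (E)-2-methylbut-2-enoate
Product: 2 ethyl (E)-2-methyl-4-oxobut-2-enoate
Conditions: SeO2, 1,4-dioxane, reflux
Reagents that add atoms: selenium dioxide, O=[Se]=O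
Why: Allylic oxidation with SeO2 (ene reaction, [2,3]-shift, further oxidation) should take place at the γ-methyl group of the enoate and leave the E alkene untouched; no stereocentre is formed.

Step 2
Reactants: 2 ethyl (E)-2-methyl-4-oxobut-2-enoate; 3 (E)-penta-1,3-diene
Product: 4 ethyl (1S,5S,6S)-6-formyl-1,5-dimethylcyclohex-3-ene-1-carboxylate
Conditions: (5S)-5-benzyl-2,2,3-trimethylimidazolidin-4-one hydrochloride (20 mol %), 3 (5 equiv), MeCN/H2O 95:5, 0 °C to rt
Reagents that add atoms: none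
Why: Iminium-catalysed Diels–Alder reaction in which the benzyl group of the catalyst covers one face of the E-iminium ion so that the diene adds to the Si face of C10 (absolute configuration of C1 and C10; their trans ester/formyl relation comes from the E alkene), the methyl-bearing diene terminus bonds to C10 (ortho rule) and the endo position of the iminium group places the C20 methyl cis to the formyl group (C11).

Step 3
Reactants: 4 ethyl (1S,5S,6S)-6-formyl-1,5-dimethylcyclohex-3-ene-1-carboxylate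
Product: 5 ethyl (1S,5S,6S)-6-(dimethoxymethyl)-1,5-dimethylcyclohex-3-ene-1-carboxylate
Conditions: HC(OMe)3, PPTS, MeOH, rt
Reagents that add atoms: trimethyl orthoformate, COC(OC)OC; methanol, CO
Why: Acid-catalysed acetalisation masks the C9 aldehyde so that the C2 ester can be reduced alone; no stereocentre is touched.

Step 4
Reactants: 5 ethyl (1S,5S,6S)-6-(dimethoxymethyl)-1,5-dimethylcyclohex-3-ene-1-carboxylate
Product: 6 [(1S,5S,6S)-6-(dimethoxymethyl)-1,5-dimethylcyclohex-3-en-1-yl]methanol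
Conditions: LiAlH4, THF, 0 °C
Reagents that add atoms: none
Why: Hydride reduction of the neopentyl ester to the primary C2 alcohol; acetal and alkene are inert.

Step 5
Reactants: 6 [(1S,5S,6S)-6-(dimethoxymethyl)-1,5-dimethylcyclohex-3-en-1-yl]methanol
Product: 7 12α,13α-epoxy alcohol (6 with a C12–C13 epoxide cis to the C2 hydroxymethyl group)
Conditions: VO(acac)2 (5 mol %), t-BuOOH, toluene, rt to 40 °C
Reagents that add atoms: tert-butyl hydroperoxide, CC(C)(C)OO
Why: Hydroxyl-directed epoxidation in which the bishomoallylic C2 hydroxyl binds vanadium and delivers oxygen to the face of C12=C13 on which it sits (α), setting C12 and C13.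

Step 6
Reactants: 7 12α,13α-epoxy alcohol
Product: 8 C2 tert-butyldiphenylsilyl ether of 7
Conditions: t-BuPh2SiCl, imidazole, DMF, rt
Reagents that add atoms: tert-butyl(chloro)diphenylsilane, CC(C)(C)[Si](Cl)(c1ccccc1)c1ccccc1
Why: Silylation of the primary alcohol with a group that outlasts the later cleavage of triethylsilyl ethers.

Step 7
Reactants: 8 C2 tert-butyldiphenylsilyl ether of 7
Product: 9 ring A allylic alcohol (12α-hydroxyl, C13=C14 alkene, C2 silyl ether, C9 dimethyl acetal)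
Conditions: Et2Al(TMP) [from 2,2,6,6-tetramethylpiperidine, n-BuLi, Et2AlCl], toluene, 0 °C
Reagents that add atoms: none
Why: Base-promoted isomerisation of an epoxide to an allylic alcohol in which aluminium binds the epoxide oxygen and the amide removes the syn hydrogen at C14 (methylene preferred over the C11 methine), so that the C13–O bond breaks and the 12α oxygen stays as the allylic hydroxyl.

Step 8
Reactants: 9 ring A allylic alcohol
Product: 10 ring A hydroxy aldehyde (C9 aldehyde, 12α-hydroxyl)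
Conditions: PPTS, acetone/H2O 9:1, 40 °C
Reagents that add atoms: water, O
Why: Mild acetal hydrolysis should free the C9 aldehyde without ionising the allylic alcohol or cleaving the silyl ether.

Step 9
Reactants: 10 ring A hydroxy aldehyde
Product: 11 ring A aldehyde (C9 aldehyde, 12α triethylsilyl ether, C2 tert-butyldiphenylsilyl ether)
Conditions: Et3SiCl, imidazole, CH2Cl2, 0 °C
Reagents that add atoms: chlorotriethylsilane, CC[Si](Cl)(CC)CC
Why: Silylation of the secondary C12 hydroxyl with a group that can later be removed together with those on C8 and C9 while the C2 silyl ether stays.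

Step 10
Reactants: 12 (R)-4-methyldihydrofuran-2(3H)-one
Product: 14 (3R,4S)-3-hydroxy-4-methyldihydrofuran-2(3H)-one, via sodium enolate 13 (not isolated)
Conditions: NaN(SiMe3)2, THF, −78 °C; 2-(phenylsulfonyl)-3-phenyloxaziridine; AcOH
Reagents that add atoms: 2-(phenylsulfonyl)-3-phenyloxaziridine, O=S(=O)(c1ccccc1)N1OC1c1ccccc1
Why: Enolate oxidation with an N-sulfonyloxaziridine, oxygen entering anti to the C17 methyl (trans product); this C8 configuration is erased again in step 14.

Step 11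
Reactants: 14 (3R,4S)-3-hydroxy-4-methyldihydrofuran-2(3H)-one
Product: 15 (3R,4S)-4-methyl-3-(triethylsilyloxy)dihydrofuran-2(3H)-one
Conditions: Et3SiCl, imidazole, DMF, rt
Reagents that add atoms: chlorotriethylsilane, CC[Si](Cl)(CC)CC
Why: Silylation of the α-hydroxyl so that the lactone can be enolised at C8.

Step 12
Reactants: 16 2-bromoprop-2-en-1-ol
Product: 17 1-{[(2-bromoprop-2-en-1-yl)oxy]methyl}-4-methoxybenzene
Conditions: NaH, 4-MeOC6H4CH2Cl, Bu4NI (cat.), THF/DMF, 0 °C to rt
Reagents that add atoms: 4-methoxybenzyl chloride, COc1ccc(CCl)cc1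
Why: Williamson etherification of the allylic alcohol.

Step 13
Reactants: 17 1-{[(2-bromoprop-2-en-1-yl)oxy]methyl}-4-methoxybenzene; 18 ethynyltrimethylsilane
Product: 19 {3-[(4-methoxybenzyloxy)methyl]but-3-en-1-yn-1-yl}trimethylsilane
Conditions: PdCl2(PPh3)2 (cat.), CuI (cat.), i-Pr2NH, THF, rt
Reagents that add atoms: none
Why: Sonogashira coupling of the alkenyl bromide with the terminal alkyne gives the C3–C6/C16 enyne.

Step 14
Reactants: 15 (3R,4S)-4-methyl-3-(triethylsilyloxy)dihydrofuran-2(3H)-one; 11 ring A aldehyde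
Product: 21 aldol adduct (C8–C9 bond; 8R; C9 carbinol as epimer mixture), via lithium enolate 20 (not isolated)
Conditions: LiN(i-Pr)2, THF, −78 °C; then 11; AcOH quench at −78 °C
Reagents that add atoms: none
Why: Aldol addition of a lactone lithium enolate in which the aldehyde is taken up on the enolate face anti to the C17 methyl, fixing the quaternary C8 (C9 trans to C18, O8 cis); the cold acidic quench is meant to prevent silyl migration from O8 to O9, and the C9 epimers converge in step 15.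

Step 15
Reactants: 21 aldol adduct
Product: 22 C9 ketone
Conditions: DMP, NaHCO3, CH2Cl2, rt
Reagents that add atoms: none
Why: Hypervalent-iodine oxidation of the secondary alcohol brings both C9 epimers to one ketone; C8 is quaternary and cannot epimerise.

Step 16
Reactants: 22 C9 ketone
Product: 23 (9S)-alcohol
Conditions: NaBH4, CeCl3·7H2O, MeOH/THF, −40 °C
Reagents that add atoms: none
Why: Luche reduction under Felkin–Anh control, hydride entering anti to the quaternary C1 on C10 and past H10, which should give the 9S carbinol; the hindered lactone is not reduced and the non-basic medium protects C10.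

Step 17
Reactants: 23 (9S)-alcohol
Product: 24 tris(triethylsilyl) ether (O8, O9, O12)
Conditions: Et3SiOTf, 2,6-lutidine, CH2Cl2, 0 °C
Reagents that add atoms: triethylsilyl trifluoromethanesulfonate, CC[Si](CC)(CC)OS(=O)(=O)C(F)(F)F
Why: Silylation of the hindered C9 hydroxyl so that only O7 can later close the lactone.

Step 18
Reactants: 24 tris(triethylsilyl) ether
Product: 25 C7 lactol (anomer mixture)
Conditions: i-Bu2AlH, CH2Cl2, −78 °C
Reagents that add atoms: none
Why: Partial reduction of the lactone, the tetrahedral aluminium intermediate being stable at −78 °C, gives the masked C7 aldehyde.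

Step 19
Reactants: 25 C7 lactol; 19 {3-[(4-methoxybenzyloxy)methyl]but-3-en-1-yn-1-yl}trimethylsilane
Product: 28 C7,C19 diol (6R,7S; C6 p-methoxybenzyl ether; C5=C16 methylene; C3≡C4 silylalkyne), via allyllithium 26 (not isolated), via allylborane 27 (not isolated)
Conditions: 19 (3 equiv), s-BuLi, THF, −78 °C; (−)-Ipc2BOMe [from (+)-α-pinene]; BF3·OEt2; then 25, −78 °C to rt; HOCH2CH2NH2
Reagents that add atoms: none
Why: γ-Alkoxyallylboration through a chair six-membered transition state on the open aldehyde form of 25: the cis arrangement of oxygen and CH2B in 27 gives the syn C6/C7 relation, and the isopinocampheyl groups direct attack to the Si face of the C7 aldehyde (reagent control).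

Step 20
Reactants: 28 C7,C19 diol
Product: 29 γ-lactone (C19 carbonyl, O–C7)
Conditions: TEMPO (20 mol %), PhI(OAc)2, CH2Cl2, rt
Reagents that add atoms: none
Why: Nitroxyl-catalysed oxidation of the primary C19 alcohol, the aldehyde being trapped by the C7 hydroxyl as a five-membered lactol that is oxidised on to the lactone; C7 and C17 are not touched.

Step 21
Reactants: 29 γ-lactone
Product: 30 C8,C9,C12 triol
Conditions: HF·pyridine, pyridine, THF, 0 °C to rt
Reagents that add atoms: none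
Why: Fluoride cleavage of the three triethylsilyl ethers; the primary tert-butyldiphenylsilyl ether and the alkynylsilane should survive buffered HF.

Step 22
Reactants: 30 C8,C9,C12 triol
Product: 31 13α,14α-epoxy triol
Conditions: VO(acac)2 (5 mol %), t-BuOOH (1.2 equiv), CH2Cl2, 0 °C to rt
Reagents that add atoms: tert-butyl hydroperoxide, CC(C)(C)OO
Why: Hydroxyl-directed epoxidation in which the allylic 12α hydroxyl delivers oxygen syn to itself onto C13=C14 (sets C13 and C14), much faster than any delivery from the remote C8 or C9 hydroxyls.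

Step 23
Reactants: 31 13α,14α-epoxy triol
Product: 32 C9,C12 diacetate
Conditions: Ac2O, DMAP, pyridine, CH2Cl2, rt
Reagents that add atoms: acetic anhydride, CC(=O)OC(C)=O
Why: Acylation of the two secondary alcohols; the tertiary C8 hydroxyl is too hindered to react.

Step 24
Reactants: 32 C9,C12 diacetate
Product: 33 iodoalkyne
Conditions: N-iodosuccinimide, AgNO3 (cat.), DMF, rt, dark
Reagents that add atoms: N-iodosuccinimide, O=C1CCC(=O)N1I
Why: Silver-catalysed iododesilylation of the alkynylsilane; acetates, epoxide and lactone are inert.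

Step 25
Reactants: 33 iodoalkyne
Product: 34 (Z)-iodo-diene
Conditions: 2-nitrobenzenesulfonyl hydrazide, Et3N, THF/i-PrOH, rt
Reagents that add atoms: none
Why: Diimide reduction delivers two hydrogens syn to the iodoalkyne and gives the Z-alkenyl iodide; the 1,1-disubstituted alkene reacts more slowly.

Step 26
Reactants: 34 (Z)-iodo-diene
Product: 35 C2 alcohol
Conditions: Bu4NF, AcOH, THF, rt to 40 °C
Reagents that add atoms: none
Why: Buffered fluoride cleaves the silyl ether without touching the acetates, the β-hydroxy lactone or the epoxide.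

Step 27
Reactants: 35 C2 alcohol
Product: 36 seco C2 aldehyde with Z-iodo-diene arm (precursor of the key step)
Conditions: DMP, NaHCO3, CH2Cl2, rt
Reagents that add atoms: none
Why: Hypervalent-iodine oxidation of the neopentyl primary alcohol; the aldehyde has no α-hydrogen and the tertiary C8 hydroxyl cannot be oxidised.

Step 28
Reactants: 36 seco C2 aldehyde
Product: 38 ten-membered C2 allylic alcohol (2S), via alkenylchromium 37 (not isolated)
Conditions: CrCl2 (15 equiv), NiCl2 (0.15 equiv), degassed DMSO/THF 3:1, rt, 36 added over 12 h to a final 0.002 M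
Reagents that add atoms: none
Why: Nozaki–Hiyama–Kishi reaction: oxidative addition of the C3–I bond to zerovalent nickel (made from NiCl2 by CrCl2) keeps the Z geometry, transmetallation hands the alkenyl group to trivalent chromium (37), and this species adds 1,2 to the C2 carbonyl while divalent chromium returns the nickel to the cycle. The closest known reaction type is the intramolecular alkenyl iodide–aldehyde coupling used to close medium and large rings. The ten-membered ring closes by C2–C3 bond formation in an exo-trig attack on the carbonyl (10-exo-trig), the two alkenes of the arm, the fused lactone and ring A limiting the conformations of the tether. The new C2 stereocentre is set by the macrocyclic transition state: with the aldehyde held on the quaternary C1, C3 is expected to reach the carbonyl carbon on its Si face, the one turned away from the C15 methyl and the ring A bonds, which gives the 2S alcohol. The step needs reaction at the C–I bond only (acetates, lactone, epoxide, free C8 hydroxyl and the C6 ether are left alone; an allylic chloride would be reduced, hence the ether), ring closure rather than intermolecular coupling (slow addition, high dilution), and no enolisation (neopentyl aldehyde).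

Step 29
Reactants: 38 ten-membered C2 allylic alcohol
Product: 39 C2 acetate
Conditions: Ac2O, DMAP, pyridine, rt
Reagents that add atoms: acetic anhydride, CC(=O)OC(C)=O
Why: Acylation of the secondary allylic alcohol; the tertiary C8 hydroxyl stays free.

Step 30
Reactants: 39 C2 acetate
Product: 40 C6 alcohol (6R)
Conditions: DDQ, CH2Cl2/pH 7 buffer, 0 °C
Reagents that add atoms: none
Why: Oxidative cleavage of the p-methoxybenzyl ether (hydride abstraction by the quinone, hydrolysis of the oxocarbenium ion) frees the C6 hydroxyl without acid or base.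

Step 31
Reactants: 40 C6 alcohol
Product: 41 brianthein Z
Conditions: PPh3, hexachloroacetone, CH2Cl2, −20 to 0 °C
Reagents that add atoms: hexachloroacetone, O=C(C(Cl)(Cl)Cl)C(Cl)(Cl)Cl
Why: Chlorination through an alkoxyphosphonium ion, chloride displacing triphenylphosphine oxide in an SN2 step with inversion at C6 (R to S) under conditions that give unrearranged allylic chlorides; the tertiary C8 hydroxyl is too hindered to be activated.

**Compound list**

1 | ethyl (E)-2-methylbut-2-enoate (ethyl tiglate) | CCOC(=O)/C(C)=C/C | starting material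
2 | ethyl (E)-2-methyl-4-oxobut-2-enoate | CCOC(=O)/C(C)=C/C=O | intermediate
3 | (E)-penta-1,3-diene | C/C=C/C=C | starting material
4 | ethyl (1S,5S,6S)-6-formyl-1,5-dimethylcyclohex-3-ene-1-carboxylate (formyl cis to both methyls, trans to the ester) | CCOC(=O)[C@]1(C)[C@H]([C@@H](C)C=CC1)C=O | intermediate
5 | ethyl (1S,5S,6S)-6-(dimethoxymethyl)-1,5-dimethylcyclohex-3-ene-1-carboxylate | CCOC(=O)[C@]1(C)[C@H]([C@@H](C)C=CC1)C(OC)OC | intermediate
6 | [(1S,5S,6S)-6-(dimethoxymethyl)-1,5-dimethylcyclohex-3-en-1-yl]methanol | OC[C@]1(C)[C@H]([C@@H](C)C=CC1)C(OC)OC | intermediate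
7 | 12α,13α-epoxy alcohol (epoxide cis to the C2 hydroxymethyl group) | OC[C@]1(C)[C@H]([C@@H](C)[C@@H]2O[C@@H]2C1)C(OC)OC | intermediate
8 | C2 tert-butyldiphenylsilyl ether of 7 | CC(C)(C)[Si](c1ccccc1)(c1ccccc1)OC[C@]1(C)[C@H]([C@@H](C)[C@@H]2O[C@@H]2C1)C(OC)OC | intermediate
9 | ring A allylic alcohol (12α-OH, C13=C14, C2 silyl ether, C9 dimethyl acetal) | CC(C)(C)[Si](c1ccccc1)(c1ccccc1)OC[C@]1(C)[C@H]([C@@H](C)[C@H](O)C=C1)C(OC)OC | intermediate
10 | ring A hydroxy aldehyde (C9 aldehyde, 12α-OH) | CC(C)(C)[Si](c1ccccc1)(c1ccccc1)OC[C@]1(C)[C@H]([C@@H](C)[C@H](O)C=C1)C=O | intermediate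
11 | ring A aldehyde (C9 aldehyde, 12α-OSiEt3, C2 OSiPh2t-Bu) | CC(C)(C)[Si](c1ccccc1)(c1ccccc1)OC[C@]1(C)[C@H]([C@@H](C)[C@H](O[Si](CC)(CC)CC)C=C1)C=O | intermediate
12 | (R)-4-methyldihydrofuran-2(3H)-one | O=C1C[C@@H](C)CO1 | starting material
13 | sodium enolate of 12 | [Na]OC1=C[C@@H](C)CO1 | intermediate
14 | (3R,4S)-3-hydroxy-4-methyldihydrofuran-2(3H)-one | O=C1[C@H](O)[C@@H](C)CO1 | intermediate
15 | (3R,4S)-4-methyl-3-(triethylsilyloxy)dihydrofuran-2(3H)-one | O=C1[C@H](O[Si](CC)(CC)CC)[C@@H](C)CO1 | intermediate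
16 | 2-bromoprop-2-en-1-ol | OCC(Br)=C | starting material
17 | 1-{[(2-bromoprop-2-en-1-yl)oxy]methyl}-4-methoxybenzene | COc1ccc(COCC(Br)=C)cc1 | intermediate
18 | ethynyltrimethylsilane | C#C[Si](C)(C)C | starting material
19 | {3-[(4-methoxybenzyloxy)methyl]but-3-en-1-yn-1-yl}trimethylsilane | COc1ccc(COCC(=C)C#C[Si](C)(C)C)cc1 | intermediate
20 | lithium enolate of 15 | [Li]OC1=C(O[Si](CC)(CC)CC)[C@@H](C)CO1 | intermediate
21 | aldol adduct (8R; C9 carbinol epimers; C7-carbonyl butanolide) | CC(C)(C)[Si](c1ccccc1)(c1ccccc1)OC[C@]1(C)[C@H]([C@@H](C)[C@H](O[Si](CC)(CC)CC)C=C1)C(O)[C@]1(O[Si](CC)(CC)CC)[C@@H](C)COC1=O | intermediate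
22 | C9 ketone | CC(C)(C)[Si](c1ccccc1)(c1ccccc1)OC[C@]1(C)[C@H]([C@@H](C)[C@H](O[Si](CC)(CC)CC)C=C1)C(=O)[C@]1(O[Si](CC)(CC)CC)[C@@H](C)COC1=O | intermediate
23 | (9S)-alcohol | CC(C)(C)[Si](c1ccccc1)(c1ccccc1)OC[C@]1(C)[C@H]([C@@H](C)[C@H](O[Si](CC)(CC)CC)C=C1)[C@H](O)[C@]1(O[Si](CC)(CC)CC)[C@@H](C)COC1=O | intermediate
24 | tris(triethylsilyl) ether (O8, O9, O12) | CC(C)(C)[Si](c1ccccc1)(c1ccccc1)OC[C@]1(C)[C@H]([C@@H](C)[C@H](O[Si](CC)(CC)CC)C=C1)[C@H](O[Si](CC)(CC)CC)[C@]1(O[Si](CC)(CC)CC)[C@@H](C)COC1=O | intermediate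
25 | C7 lactol (anomer mixture) | CC(C)(C)[Si](c1ccccc1)(c1ccccc1)OC[C@]1(C)[C@H]([C@@H](C)[C@H](O[Si](CC)(CC)CC)C=C1)[C@H](O[Si](CC)(CC)CC)[C@]1(O[Si](CC)(CC)CC)[C@@H](C)COC1O | intermediate
26 | allyllithium from 19 (lithium on the carbon bearing the ether oxygen) | COc1ccc(COC([Li])C(=C)C#C[Si](C)(C)C)cc1 | intermediate
27 | γ-alkoxyallyl diisopinocampheylborane (ether oxygen cis to CH2B) | COc1ccc(CO/C=C(/C#C[Si](C)(C)C)CB([C@@H]2C[C@@H]3C[C@H]([C@H]2C)C3(C)C)[C@@H]2C[C@@H]3C[C@H]([C@H]2C)C3(C)C)cc1 | intermediate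
28 | C7,C19 diol (6R,7S; C6 p-methoxybenzyl ether) | CC(C)(C)[Si](c1ccccc1)(c1ccccc1)OC[C@]1(C)[C@H]([C@@H](C)[C@H](O[Si](CC)(CC)CC)C=C1)[C@H](O[Si](CC)(CC)CC)[C@](O[Si](CC)(CC)CC)([C@@H](C)CO)[C@@H](O)[C@H](OCc1ccc(OC)cc1)C(=C)C#C[Si](C)(C)C | intermediate
29 | γ-lactone (C19 carbonyl, O–C7) with silylated enyne arm | CC(C)(C)[Si](c1ccccc1)(c1ccccc1)OC[C@]1(C)[C@H]([C@@H](C)[C@H](O[Si](CC)(CC)CC)C=C1)[C@H](O[Si](CC)(CC)CC)[C@]1(O[Si](CC)(CC)CC)[C@@H](C)C(=O)O[C@H]1[C@@H](C(=C)C#C[Si](C)(C)C)OCc1ccc(OC)cc1 | intermediate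
30 | C8,C9,C12 triol | CC(C)(C)[Si](c1ccccc1)(c1ccccc1)OC[C@]1(C)[C@H]([C@@H](C)[C@H](O)C=C1)[C@H](O)[C@]1(O)[C@@H](C)C(=O)O[C@H]1[C@@H](C(=C)C#C[Si](C)(C)C)OCc1ccc(OC)cc1 | intermediate
31 | 13α,14α-epoxy triol | CC(C)(C)[Si](c1ccccc1)(c1ccccc1)OC[C@]2(C)[C@H]([C@@H](C)[C@H](O)[C@@H]3O[C@@H]32)[C@H](O)[C@]2(O)[C@@H](C)C(=O)O[C@H]2[C@@H](C(=C)C#C[Si](C)(C)C)OCc1ccc(OC)cc1 | intermediate
32 | C9,C12 diacetate | CC(C)(C)[Si](c1ccccc1)(c1ccccc1)OC[C@]2(C)[C@H]([C@@H](C)[C@H](OC(C)=O)[C@@H]3O[C@@H]32)[C@H](OC(C)=O)[C@]2(O)[C@@H](C)C(=O)O[C@H]2[C@@H](C(=C)C#C[Si](C)(C)C)OCc1ccc(OC)cc1 | intermediate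
33 | iodoalkyne | CC(C)(C)[Si](c1ccccc1)(c1ccccc1)OC[C@]2(C)[C@H]([C@@H](C)[C@H](OC(C)=O)[C@@H]3O[C@@H]32)[C@H](OC(C)=O)[C@]2(O)[C@@H](C)C(=O)O[C@H]2[C@@H](C(=C)C#CI)OCc1ccc(OC)cc1 | intermediate
34 | (Z)-iodo-diene | CC(C)(C)[Si](c1ccccc1)(c1ccccc1)OC[C@]2(C)[C@H]([C@@H](C)[C@H](OC(C)=O)[C@@H]3O[C@@H]32)[C@H](OC(C)=O)[C@]2(O)[C@@H](C)C(=O)O[C@H]2[C@@H](C(=C)/C=C\I)OCc1ccc(OC)cc1 | intermediate
35 | C2 alcohol | OC[C@]2(C)[C@H]([C@@H](C)[C@H](OC(C)=O)[C@@H]3O[C@@H]32)[C@H](OC(C)=O)[C@]2(O)[C@@H](C)C(=O)O[C@H]2[C@@H](C(=C)/C=C\I)OCc1ccc(OC)cc1 | intermediate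
36 | seco C2 aldehyde with Z-iodo-diene arm and (6R) p-methoxybenzyl ether | O=C[C@]2(C)[C@H]([C@@H](C)[C@H](OC(C)=O)[C@@H]3O[C@@H]32)[C@H](OC(C)=O)[C@]2(O)[C@@H](C)C(=O)O[C@H]2[C@@H](C(=C)/C=C\I)OCc1ccc(OC)cc1 | intermediate
37 | Z-alkenylchromium dichloride at C3 | O=C[C@]2(C)[C@H]([C@@H](C)[C@H](OC(C)=O)[C@@H]3O[C@@H]32)[C@H](OC(C)=O)[C@]2(O)[C@@H](C)C(=O)O[C@H]2[C@@H](C(=C)/C=C\[Cr](Cl)Cl)OCc1ccc(OC)cc1 | intermediate
38 | ten-membered C2 allylic alcohol (2S; C6 p-methoxybenzyl ether) | C=C1/C=C\[C@H](O)[C@]2(C)[C@H]([C@@H](C)[C@H](OC(C)=O)[C@@H]3O[C@@H]32)[C@H](OC(C)=O)[C@]2(O)[C@@H](C)C(=O)O[C@H]2[C@@H]1OCc1ccc(OC)cc1 | intermediate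
39 | C2 acetate | C=C1/C=C\[C@H](OC(C)=O)[C@]2(C)[C@H]([C@@H](C)[C@H](OC(C)=O)[C@@H]3O[C@@H]32)[C@H](OC(C)=O)[C@]2(O)[C@@H](C)C(=O)O[C@H]2[C@@H]1OCc1ccc(OC)cc1 | intermediate
40 | C6 alcohol (6R) | C=C1/C=C\[C@H](OC(C)=O)[C@]2(C)[C@H]([C@@H](C)[C@H](OC(C)=O)[C@@H]3O[C@@H]32)[C@H](OC(C)=O)[C@]2(O)[C@@H](C)C(=O)O[C@H]2[C@@H]1O | intermediate
41 | brianthein Z | C=C1/C=C\[C@H](OC(C)=O)[C@]2(C)[C@H]([C@@H](C)[C@H](OC(C)=O)[C@@H]3O[C@@H]32)[C@H](OC(C)=O)[C@]2(O)[C@@H](C)C(=O)O[C@H]2[C@H]1Cl | target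

**Count and risks**

Total step count: 31. Longest linear sequence: 27 steps (steps 1–9 and 14–31).

The three steps most likely to fail:

Step 28 (ring closure). The alkenylchromium may be protonated or may couple intermolecularly before it reaches the hindered neopentyl aldehyde, and the facial selectivity at C2 may be poor. Fallback: the ring is closed through an sp carbon, which asks less bending of the tether. Setting out from 33, desilylation (Bu4NF, AcOH) should give the iodoalkyne alcohol F1 and oxidation (DMP) the iodoalkyne aldehyde F2. CrCl2 in THF (a haloalkyne needs no nickel) should then form the alkynylchromium species F3, which closes the ring to the cyclic enynol F4. Z-selective semireduction of the enyne with zinc activated by Cu(OAc)2 and AgNO3 in MeOH/H2O comes back to the route at 38.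

Step 14 (aldol). Bond formation between the fully substituted enolate carbon and the aldehyde on the crowded C10 may stall or revert (retro-aldol), and the O8 silyl group may migrate to the new C9 alkoxide. Fallback: acylation instead of aldol. Setting out from 11, oxidation (NaClO2, NaH2PO4, 2-methylbut-2-ene, t-BuOH/H2O) should give the carboxylic acid F5, and 1-chloro-N,N,2-trimethylprop-1-en-1-amine the acid chloride F6. Addition of F6 to the lithium enolate 20 at −78 °C (irreversible Claisen-type C-acylation) comes back to the route at 22; step 15 is then not needed.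

Step 19 (γ-alkoxyallylboration). s-BuLi may add to the conjugated enyne of 19 instead of removing the allylic proton, and the hindered lactol may open too slowly for the borane. Fallback: the alkyne is put on after the allylation. The silyl allyl ether F7 (from 17 and Me3SiSiMe3 with Pd(PPh3)4) is metallated with s-BuLi to the allyllithium F8 and converted with (−)-Ipc2BOMe and BF3·OEt2 into the borane F9. Setting out from 25, F9 should give the diol F10 and TEMPO/PhI(OAc)2 the lactone F11. N-Iodosuccinimide (iododesilylation) should give the alkenyl iodide F12, and Sonogashira coupling of F12 with 18 (PdCl2(PPh3)2, CuI, i-Pr2NH) comes back to the route at 29.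

**Further compounds**

F1 | step 28 | iodoalkyne C2 alcohol | OC[C@]2(C)[C@H]([C@@H](C)[C@H](OC(C)=O)[C@@H]3O[C@@H]32)[C@H](OC(C)=O)[C@]2(O)[C@@H](C)C(=O)O[C@H]2[C@@H](C(=C)C#CI)OCc1ccc(OC)cc1
F2 | step 28 | iodoalkyne C2 aldehyde | O=C[C@]2(C)[C@H]([C@@H](C)[C@H](OC(C)=O)[C@@H]3O[C@@H]32)[C@H](OC(C)=O)[C@]2(O)[C@@H](C)C(=O)O[C@H]2[C@@H](C(=C)C#CI)OCc1ccc(OC)cc1
F3 | step 28 | alkynylchromium dichloride at C3 | O=C[C@]2(C)[C@H]([C@@H](C)[C@H](OC(C)=O)[C@@H]3O[C@@H]32)[C@H](OC(C)=O)[C@]2(O)[C@@H](C)C(=O)O[C@H]2[C@@H](C(=C)C#C[Cr](Cl)Cl)OCc1ccc(OC)cc1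
F4 | step 28 | ten-membered cyclic enynol (C3≡C4, 2S) | C=C1C#C[C@H](O)[C@]2(C)[C@H]([C@@H](C)[C@H](OC(C)=O)[C@@H]3O[C@@H]32)[C@H](OC(C)=O)[C@]2(O)[C@@H](C)C(=O)O[C@H]2[C@@H]1OCc1ccc(OC)cc1
F5 | step 14 | ring A C9 carboxylic acid | CC(C)(C)[Si](c1ccccc1)(c1ccccc1)OC[C@]1(C)[C@H]([C@@H](C)[C@H](O[Si](CC)(CC)CC)C=C1)C(=O)O
F6 | step 14 | ring A C9 acid chloride | CC(C)(C)[Si](c1ccccc1)(c1ccccc1)OC[C@]1(C)[C@H]([C@@H](C)[C@H](O[Si](CC)(CC)CC)C=C1)C(=O)Cl
F7 | step 19 | 1-methoxy-4-({[2-(trimethylsilyl)prop-2-en-1-yl]oxy}methyl)benzene | COc1ccc(COCC(=C)[Si](C)(C)C)cc1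
F8 | step 19 | allyllithium from F7 | COc1ccc(COC([Li])C(=C)[Si](C)(C)C)cc1
F9 | step 19 | 2-silyl γ-alkoxyallyl diisopinocampheylborane | COc1ccc(CO/C=C(/[Si](C)(C)C)CB([C@@H]2C[C@@H]3C[C@H]([C@H]2C)C3(C)C)[C@@H]2C[C@@H]3C[C@H]([C@H]2C)C3(C)C)cc1
F10 | step 19 | C7,C19 diol with C5 trimethylsilyl group | CC(C)(C)[Si](c1ccccc1)(c1ccccc1)OC[C@]1(C)[C@H]([C@@H](C)[C@H](O[Si](CC)(CC)CC)C=C1)[C@H](O[Si](CC)(CC)CC)[C@](O[Si](CC)(CC)CC)([C@@H](C)CO)[C@@H](O)[C@H](OCc1ccc(OC)cc1)C(=C)[Si](C)(C)C
F11 | step 19 | γ-lactone with C5 trimethylsilyl group | CC(C)(C)[Si](c1ccccc1)(c1ccccc1)OC[C@]1(C)[C@H]([C@@H](C)[C@H](O[Si](CC)(CC)CC)C=C1)[C@H](O[Si](CC)(CC)CC)[C@]1(O[Si](CC)(CC)CC)[C@@H](C)C(=O)O[C@H]1[C@@H](C(=C)[Si](C)(C)C)OCc1ccc(OC)cc1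
F12 | step 19 | γ-lactone with C5 iodide | CC(C)(C)[Si](c1ccccc1)(c1ccccc1)OC[C@]1(C)[C@H]([C@@H](C)[C@H](O[Si](CC)(CC)CC)C=C1)[C@H](O[Si](CC)(CC)CC)[C@]1(O[Si](CC)(CC)CC)[C@@H](C)C(=O)O[C@H]1[C@@H](C(I)=C)OCc1ccc(OC)cc1
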